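A small excess of nucleophile in the charge, 2.20 M against 2.0 M of electrophile, stands at 80 °C in a closed flask, and the target is the one thing followed.

- Tuesday's: electrophile 2 M; nucleophile 2.2 M; temperature 80 °C; the very flask that is asked about, followed so far
- flask: electrophile 2.0 M; nucleophile 2.20 M; temperature 80 °C; time 80 min

- Tuesday's (time / min: target / %): 6.00: 17; 10.0: 24; 20.0: 35; 30.0: 35; 50.0: 42; 80.0: 32

(each reading ± 2 percentage points)

- alpha: at 80 min take out 90% of the target then present, then wait 25 min
- delta: at 80 min raise the temperature by 20 K, then wait 25 min
- zeta: change nothing and wait 25 min more

- target taken out counts as made
- the analysis behind the earlier runs scatters by 2 percentage points, standard deviation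
- the earlier runs do not show what temperature does; that part of a forecast is a guess

- target, in percent of the electrophile first charged, at 80 min
- what to do for the largest gain in target; "none" if nothing gains more than 2 percentage points (alpha / delta / zeta / none)
- target present, with what was taken out counted in, in percent of the electrophile first charged, after delta
- target present, with what was taken out counted in, in percent of the electrophile first charged, after zeta

How fast does this flask start? It shows 17% after 6.00 min, so at that pace the electrophile charge would be target in 35.3 min. Yet 50.0 min, longer than that time, shows 42%.

How fast is target lost? If the fall from 42% to 32% is pure loss, the readings give a lifetime of 110 min.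

And how much target has been made? What stands plus what was lost, which is the area under the readings divided by that lifetime: 56.1%.

Isn't that weak? Yes: its lifetime rests on two scattered readings and on assuming no making at the end, so it is a reading and no more.

Then why should making slow near there? My supposition is that each joining sets free something that ties up a second nucleophile. Nucleophile is then the limiting reagent, since 2.20 M is less than twice 2.0 M. Its charge pays for 55.0%, the paid share: the share of the electrophile charge that the nucleophile charge covers at two per target. The count from the readings lies close to it, and the two come from different things.

Your call? I take 32% for now. With the count near the paid share, I expect alpha to add less than 2 percentage points and waiting to lose target, and heating is a guess, so I say none.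

The forecast parts from me on the choice: 33% now, 25% after zeta, 13% after delta and alpha as best, with “about 10% of the electrophile left”.

The flask gives 34.3% now, 30.2% after zeta and 15.2% after delta, and the best choice is none: alpha changes the target by 0.78 points, zeta by −4.1 points and delta by −19 points.

    electrophile + nucleophile → acid set free + target (k = 3.00 × 10⁻⁴ M⁻¹ s⁻¹, Ea = 88.0 kJ mol⁻¹)
    nucleophile + acid set free ⇌ protonated nucleophile, settled at all times (K = 390 M⁻¹, ΔH = −48.0 kJ mol⁻¹)
    electrophile + target → side product (k = 1.80 × 10⁻⁵ M⁻¹ s⁻¹, Ea = 92.0 kJ mol⁻¹)
    target → over-reaction product (k = 1.00 × 10⁻⁴ s⁻¹, Ea = 99.0 kJ mol⁻¹)
    (constants at 80 °C)

At 80.0 min this flask holds 1.04 M of protonated nucleophile and 4.4% of its nucleophile charge, and its target made so far, with the side product halved since it counts as two, comes to 53.2%, against the paid share of 55.0%. The neighbour charged with 0.55 M of nucleophile has a paid share of 13.8%, a quarter of this flask's. At 80.0 min that neighbour keeps 2.69% of its nucleophile charge, its target made so far, counted the same way, comes to 14.4%, and its target present stands at 8.86%.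

Readings and results were generated by integration for an exercise.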